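**Plan**
- Retrosynthesis: the aryl–C7 and aryl–C7′ bonds are cut first, each back to a CH2–CO2H arm. The two extra carboxyl carbons are then joined as the C4=C5 alkene of a cyclohexene, and C7–C8 and C7′–C8′ are cut by a retro-[4+2] to buta-1,3-diene and a fumarate diester.
- Enabling feature: the chain C7–C8(C9)–C8′(C9′)–C7′, with C9 and C9′ on a C2-symmetric backbone, is C6–C1(CO2R)–C2(CO2R)–C3 of a trans-cyclohex-4-ene-1,2-dicarboxylate. Only the ring carbons C4 and C5 are absent from the target.
- Forward order: esterification, then Diels–Alder closure of the one (temporary) six-membered ring, reduction and silylation, and ozonolytic ring opening with an unsymmetrical work-up. Two decarboxylative arylations follow (3,4-dimethoxyphenyl first, O-benzyl syringyl second), then desilylation, acetylation and debenzylation.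
- Stereochemistry: C8 and C8′ (both R) are set together in the cycloaddition, trans from the E-fumarate and absolute sense from the two (+)-menthyl esters. Afterwards they never become enolisable or radical centres.

Key step: step 2

Remark on the chemistry: lignan numbering is used (unprimed = 3,4-dimethoxyphenyl half, primed = 4-hydroxy-3,5-dimethoxyphenyl half). The sense of induction of the (+)-menthyl ester is taken as the mirror image of that established for the (−)-menthyl ester under the same Lewis acid conditions, and the sign of rotation of diol 6 would be compared with the value on record before material is carried forward.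

**Step 1**
Reactants: 1 (+)-menthol; 2 fumaryl chloride
Product: 3 di-(+)-menthyl fumarate, bis[(1S,2R,5S)-5-methyl-2-(propan-2-yl)cyclohexyl] (2E)-but-2-enedioate
Conditions: 1 (2.1 equiv), Et3N, DMAP (cat.), CH2Cl2, 0 °C → rt
Reagents that add atoms: none
Why: Double nucleophilic acyl substitution of the diacid chloride by the secondary alcohol (DMAP-assisted esterification) should give the diester with the E alkene and the menthyl stereocentres untouched.

**Step 2**
Reactants: 3 di-(+)-menthyl fumarate; 4 buta-1,3-diene
Product: 5 di-(+)-menthyl (1R,2R)-cyclohex-4-ene-1,2-dicarboxylate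
Conditions: 4 (excess), Et2AlCl (2 equiv), toluene/hexane, −78 → −40 °C; dilute HCl quench; recrystallisation
Reagents that add atoms: none
Why: Et2AlCl binds the ester carbonyls, lowers the fumarate LUMO and holds each enoate in the s-trans conformation, and s-cis butadiene then adds in a concerted, suprafacial [4+2] cycloaddition; the closest known reaction type is the Lewis-acid-promoted asymmetric Diels–Alder reaction of a chiral fumarate diester, which is this very substrate class. The cyclohexene ring, the only ring made in the route and a temporary one, closes by intermolecular [4+2] annulation in which the future C7–C8 and C7′–C8′ bonds form together at the two termini of the diene. The trans relation of the two new stereocentres follows from the E geometry of the dienophile, which a concerted suprafacial addition transfers unchanged. Their absolute configuration is controlled by the two (1S,2R,5S)-menthyl groups, whose isopropyl-bearing flanks screen the same face of the C2-symmetric aluminium-bound fumarate, so that attack on the open face should give the (1R,2R) adduct. The step needs only diastereofacial selectivity, since regiochemistry and endo/exo orientation are moot with a symmetrical diene and a symmetrical dienophile; the double shielding at low temperature should secure it, and crystallisation of 5 should remove any minor diastereomer.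

**Step 3**
Reactants: 5 di-(+)-menthyl (1R,2R)-cyclohex-4-ene-1,2-dicarboxylate
Product: 6 [(1R,2R)-cyclohex-4-ene-1,2-diyl]dimethanol
Conditions: LiAlH4, THF, 0 °C → reflux; H2O, aq. NaOH work-up; (+)-menthol recovered
Reagents that add atoms: none
Why: Hydride reduction of both hindered esters to primary alcohols should leave the isolated alkene and the two stereocentres untouched and release the auxiliary for re-use.

**Step 4**
Reactants: 6 [(1R,2R)-cyclohex-4-ene-1,2-diyl]dimethanol
Product: 7 (4R,5R)-4,5-bis[(tert-butyldimethylsilyloxy)methyl]cyclohexene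
Conditions: TBSCl, imidazole, DMF, rt
Reagents that add atoms: tert-butyldimethylsilyl chloride, CC(C)(C)[Si](C)(C)Cl
Why: Imidazole-mediated silylation of the two primary alcohols should be clean and gives ethers that withstand ozone, chlorite, organozinc reagents and aqueous LiOH.

**Step 5**
Reactants: 7 (4R,5R)-4,5-bis[(tert-butyldimethylsilyloxy)methyl]cyclohexene
Product: 10 methyl (3R,4R)-3,4-bis[(tert-butyldimethylsilyloxy)methyl]-6-oxohexanoate, via methoxy hydroperoxide aldehyde 8 (not isolated), via peracetate aldehyde 9 (not isolated)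
Conditions: O3, NaHCO3, CH2Cl2/MeOH (5:1), −78 °C; N2 purge; then Ac2O, Et3N, CH2Cl2, 0 °C → rt
Reagents that add atoms: ozone, [O-][O+]=O; methanol, CO
Why: Ozonolysis in methanol (Criegee mechanism) traps the carbonyl oxide as a methoxy hydroperoxide while the other terminus stays an aldehyde under NaHCO3 buffering, and acetylation of the hydroperoxide followed by base-induced loss of acetic acid turns that terminus into the methyl ester (ozonolysis with unsymmetrical work-up), the C2 symmetry of 7 making both cleavage senses give the same compound.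

**Step 6**
Reactants: 10 methyl (3R,4R)-3,4-bis[(tert-butyldimethylsilyloxy)methyl]-6-oxohexanoate
Product: 11 (3R,4R)-3,4-bis[(tert-butyldimethylsilyloxy)methyl]-6-methoxy-6-oxohexanoic acid
Conditions: NaClO2, NaH2PO4, 2-methylbut-2-ene, t-BuOH/H2O, 0 °C → rt
Reagents that add atoms: sodium chlorite (NaClO2), [Na+].[O-]Cl=O
Why: The Pinnick oxidation converts the aldehyde into the acid under buffered conditions that spare silyl ethers and the ester, and the stereocentre beta to the carbonyl cannot epimerise.

**Step 7**
Reactants: 11 (3R,4R)-3,4-bis[(tert-butyldimethylsilyloxy)methyl]-6-methoxy-6-oxohexanoic acid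
Product: 12 1-(1,3-dioxoisoindolin-2-yl) 6-methyl (3R,4R)-3,4-bis[(tert-butyldimethylsilyloxy)methyl]hexanedioate
Conditions: N-hydroxyphthalimide, DIC, DMAP (cat.), CH2Cl2, rt
Reagents that add atoms: N-hydroxyphthalimide, O=C1N(O)C(=O)c2ccccc12
Why: Carbodiimide coupling (Steglich-type esterification) of the acid with N-hydroxyphthalimide should give the isolable redox-active ester that serves as the alkyl radical precursor.

**Step 8**
Reactants: 12 the N-(acyloxy)phthalimide ester from step 7; 13 4-bromo-1,2-dimethoxybenzene
Product: 16 methyl (3R,4R)-3,4-bis[(tert-butyldimethylsilyloxy)methyl]-5-(3,4-dimethoxyphenyl)pentanoate, via arylmagnesium bromide 14 (not isolated), via arylzinc chloride 15 (not isolated)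
Conditions: 13, Mg, LiCl, THF, rt; ZnCl2, THF; then 12, NiCl2(glyme) (20 mol%), 4,4′-di-tert-butyl-2,2′-bipyridine (40 mol%), THF/DMF, rt
Reagents that add atoms: none
Why: In this nickel-catalysed decarboxylative Negishi-type arylation the arylzinc (from magnesium insertion and transmetalation to ZnCl2) arylates the divalent nickel precatalyst, a low-valent arylnickel species reduces the phthalimide ester by single-electron transfer, CO2 is lost, and the primary radical is captured at nickel and reductively eliminated to form the aryl–C7 bond, while the methyl ester and silyl ethers tolerate the organozinc and the neighbouring stereocentre keeps all four of its bonds.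

**Step 9**
Reactants: 16 methyl (3R,4R)-3,4-bis[(tert-butyldimethylsilyloxy)methyl]-5-(3,4-dimethoxyphenyl)pentanoate
Product: 17 (3R,4R)-3,4-bis[(tert-butyldimethylsilyloxy)methyl]-5-(3,4-dimethoxyphenyl)pentanoic acid
Conditions: LiOH·H2O, THF/MeOH/H2O, rt; then 1 M HCl to pH 4, 0 °C
Reagents that add atoms: lithium hydroxide (LiOH), [Li+].[OH-]
Why: Saponification of the unhindered methyl ester leaves the primary TBS ethers and the non-enolisable stereocentres untouched, and acidification only to pH 4 frees the acid without desilylation.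

**Step 10**
Reactants: 17 (3R,4R)-3,4-bis[(tert-butyldimethylsilyloxy)methyl]-5-(3,4-dimethoxyphenyl)pentanoic acid
Product: 18 1,3-dioxoisoindolin-2-yl (3R,4R)-3,4-bis[(tert-butyldimethylsilyloxy)methyl]-5-(3,4-dimethoxyphenyl)pentanoate
Conditions: N-hydroxyphthalimide, DIC, DMAP (cat.), CH2Cl2, rt
Reagents that add atoms: N-hydroxyphthalimide, O=C1N(O)C(=O)c2ccccc12
Why: The same Steglich-type activation as in step 7 should convert the second carboxyl arm into its redox-active ester.

**Step 11**
Reactants: 19 4-bromo-2,6-dimethoxyphenol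
Product: 20 2-(benzyloxy)-5-bromo-1,3-dimethoxybenzene
Conditions: BnBr, K2CO3, DMF, rt
Reagents that add atoms: benzyl bromide, BrCc1ccccc1
Why: Williamson etherification masks the acidic phenol, which would quench the organometallic reagents, as a benzyl ether that can be removed at the end by hydrogenolysis without touching acetates.

**Step 12**
Reactants: 18 the N-(acyloxy)phthalimide ester from step 10; 20 2-(benzyloxy)-5-bromo-1,3-dimethoxybenzene
Product: 23 (2R,3R)-2-[4-(benzyloxy)-3,5-dimethoxybenzyl]-3-(3,4-dimethoxybenzyl)butane-1,4-diol bis(tert-butyldimethylsilyl) ether, via arylmagnesium bromide 21 (not isolated), via arylzinc chloride 22 (not isolated)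
Conditions: 20, Mg, LiCl, THF, rt; ZnCl2, THF; then 18, NiCl2(glyme) (20 mol%), 4,4′-di-tert-butyl-2,2′-bipyridine (40 mol%), THF/DMF, rt
Reagents that add atoms: none
Why: The second nickel-catalysed decarboxylative Negishi-type arylation, by the same radical capture and reductive elimination sequence as in step 8, should form the aryl–C7′ bond, with the benzyl ether inert to the magnesium and zinc reagents and the adjacent stereocentre again only a spectator.

**Step 13**
Reactants: 23 the bis(tert-butyldimethylsilyl) ether from step 12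
Product: 24 (2R,3R)-2-[4-(benzyloxy)-3,5-dimethoxybenzyl]-3-(3,4-dimethoxybenzyl)butane-1,4-diol
Conditions: Bu4NF, THF, 0 °C → rt
Reagents that add atoms: none
Why: Fluoride-induced desilylation, driven by Si–F bond formation, cleaves both primary TBS ethers and leaves the benzyl and methyl aryl ethers intact.

**Step 14**
Reactants: 24 (2R,3R)-2-[4-(benzyloxy)-3,5-dimethoxybenzyl]-3-(3,4-dimethoxybenzyl)butane-1,4-diol
Product: 25 (2R,3R)-2-[4-(benzyloxy)-3,5-dimethoxybenzyl]-3-(3,4-dimethoxybenzyl)butane-1,4-diyl diacetate
Conditions: Ac2O, pyridine, DMAP (cat.), CH2Cl2, rt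
Reagents that add atoms: acetic anhydride, CC(=O)OC(C)=O
Why: DMAP-catalysed acetylation installs the two primary acetates of the target while the phenol is still benzylated, so no aryl acetate can form.

**Step 15**
Reactants: 25 (2R,3R)-2-[4-(benzyloxy)-3,5-dimethoxybenzyl]-3-(3,4-dimethoxybenzyl)butane-1,4-diyl diacetate
Product: 26 Justin C, (2R,3R)-2-(3,4-dimethoxybenzyl)-3-(4-hydroxy-3,5-dimethoxybenzyl)butane-1,4-diyl diacetate
Conditions: H2 (1 atm), 10% Pd/C, EtOAc, rt
Reagents that add atoms: none
Why: Palladium-catalysed hydrogenolysis cleaves the O–benzyl bond in a non-nucleophilic solvent and leaves the acetates, the aryl methyl ethers and the unactivated ArCH2–C bonds alone, giving the target with both stereocentres as set in step 2.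

**Compound list**
1 | (+)-menthol, (1S,2R,5S)-5-methyl-2-(propan-2-yl)cyclohexan-1-ol | CC(C)[C@H]1CC[C@H](C)C[C@@H]1O | starting material
2 | fumaryl chloride | O=C(Cl)/C=C/C(=O)Cl | starting material
3 | di-(+)-menthyl fumarate | O=C(/C=C/C(=O)O[C@H]1C[C@@H](C)CC[C@@H]1C(C)C)O[C@H]1C[C@@H](C)CC[C@@H]1C(C)C | intermediate
4 | buta-1,3-diene | C=CC=C | starting material
5 | di-(+)-menthyl (1R,2R)-cyclohex-4-ene-1,2-dicarboxylate | C1[C@@H](C(=O)O[C@H]2C[C@@H](C)CC[C@@H]2C(C)C)[C@H](C(=O)O[C@H]2C[C@@H](C)CC[C@@H]2C(C)C)CC=C1 | intermediate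
6 | [(1R,2R)-cyclohex-4-ene-1,2-diyl]dimethanol | C1[C@@H](CO)[C@H](CO)CC=C1 | intermediate
7 | (4R,5R)-4,5-bis[(tert-butyldimethylsilyloxy)methyl]cyclohexene | C1[C@@H](CO[Si](C)(C)C(C)(C)C)[C@H](CO[Si](C)(C)C(C)(C)C)CC=C1 | intermediate
8 | (3R,4R)-3,4-bis[(tert-butyldimethylsilyloxy)methyl]-6-hydroperoxy-6-methoxyhexanal (epimers at C6; not isolated) | O=CC[C@@H](CO[Si](C)(C)C(C)(C)C)[C@H](CO[Si](C)(C)C(C)(C)C)CC(OC)OO | intermediate
9 | (3R,4R)-3,4-bis[(tert-butyldimethylsilyloxy)methyl]-1-methoxy-6-oxohexyl ethaneperoxoate (epimers at C1; not isolated) | O=CC[C@@H](CO[Si](C)(C)C(C)(C)C)[C@H](CO[Si](C)(C)C(C)(C)C)CC(OC)OOC(C)=O | intermediate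
10 | methyl (3R,4R)-3,4-bis[(tert-butyldimethylsilyloxy)methyl]-6-oxohexanoate | O=CC[C@@H](CO[Si](C)(C)C(C)(C)C)[C@H](CO[Si](C)(C)C(C)(C)C)CC(=O)OC | intermediate
11 | (3R,4R)-3,4-bis[(tert-butyldimethylsilyloxy)methyl]-6-methoxy-6-oxohexanoic acid | OC(=O)C[C@@H](CO[Si](C)(C)C(C)(C)C)[C@H](CO[Si](C)(C)C(C)(C)C)CC(=O)OC | intermediate
12 | 1-(1,3-dioxoisoindolin-2-yl) 6-methyl (3R,4R)-3,4-bis[(tert-butyldimethylsilyloxy)methyl]hexanedioate | O=C(C[C@@H](CO[Si](C)(C)C(C)(C)C)[C@H](CO[Si](C)(C)C(C)(C)C)CC(=O)OC)ON1C(=O)c2ccccc2C1=O | intermediate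
13 | 4-bromo-1,2-dimethoxybenzene | COc1ccc(Br)cc1OC | starting material
14 | (3,4-dimethoxyphenyl)magnesium bromide (not isolated) | COc1ccc([Mg]Br)cc1OC | intermediate
15 | (3,4-dimethoxyphenyl)zinc chloride (not isolated) | COc1ccc([Zn]Cl)cc1OC | intermediate
16 | methyl (3R,4R)-3,4-bis[(tert-butyldimethylsilyloxy)methyl]-5-(3,4-dimethoxyphenyl)pentanoate | COc1ccc(C[C@@H](CO[Si](C)(C)C(C)(C)C)[C@H](CO[Si](C)(C)C(C)(C)C)CC(=O)OC)cc1OC | intermediate
17 | (3R,4R)-3,4-bis[(tert-butyldimethylsilyloxy)methyl]-5-(3,4-dimethoxyphenyl)pentanoic acid | COc1ccc(C[C@@H](CO[Si](C)(C)C(C)(C)C)[C@H](CO[Si](C)(C)C(C)(C)C)CC(=O)O)cc1OC | intermediate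
18 | 1,3-dioxoisoindolin-2-yl (3R,4R)-3,4-bis[(tert-butyldimethylsilyloxy)methyl]-5-(3,4-dimethoxyphenyl)pentanoate | COc1ccc(C[C@@H](CO[Si](C)(C)C(C)(C)C)[C@H](CO[Si](C)(C)C(C)(C)C)CC(=O)ON2C(=O)c3ccccc3C2=O)cc1OC | intermediate
19 | 4-bromo-2,6-dimethoxyphenol | COc1cc(Br)cc(OC)c1O | starting material
20 | 2-(benzyloxy)-5-bromo-1,3-dimethoxybenzene | COc1cc(Br)cc(OC)c1OCc2ccccc2 | intermediate
21 | [4-(benzyloxy)-3,5-dimethoxyphenyl]magnesium bromide (not isolated) | COc1cc([Mg]Br)cc(OC)c1OCc2ccccc2 | intermediate
22 | [4-(benzyloxy)-3,5-dimethoxyphenyl]zinc chloride (not isolated) | COc1cc([Zn]Cl)cc(OC)c1OCc2ccccc2 | intermediate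
23 | (2R,3R)-2-[4-(benzyloxy)-3,5-dimethoxybenzyl]-3-(3,4-dimethoxybenzyl)butane-1,4-diol bis(tert-butyldimethylsilyl) ether | COc1ccc(C[C@@H](CO[Si](C)(C)C(C)(C)C)[C@H](CO[Si](C)(C)C(C)(C)C)Cc2cc(OC)c(OCc3ccccc3)c(OC)c2)cc1OC | intermediate
24 | (2R,3R)-2-[4-(benzyloxy)-3,5-dimethoxybenzyl]-3-(3,4-dimethoxybenzyl)butane-1,4-diol | COc1ccc(C[C@@H](CO)[C@H](CO)Cc2cc(OC)c(OCc3ccccc3)c(OC)c2)cc1OC | intermediate
25 | (2R,3R)-2-[4-(benzyloxy)-3,5-dimethoxybenzyl]-3-(3,4-dimethoxybenzyl)butane-1,4-diyl diacetate | COc1ccc(C[C@@H](COC(C)=O)[C@H](COC(C)=O)Cc2cc(OC)c(OCc3ccccc3)c(OC)c2)cc1OC | intermediate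
26 | Justin C, (2R,3R)-2-(3,4-dimethoxybenzyl)-3-(4-hydroxy-3,5-dimethoxybenzyl)butane-1,4-diyl diacetate | COc1ccc(C[C@@H](COC(C)=O)[C@H](COC(C)=O)Cc2cc(OC)c(O)c(OC)c2)cc1OC | target

**Step count**
Total: 15 steps. Longest linear sequence: 14 steps (steps 1–10 and 12–15; step 11 is a one-step branch).

**Steps most likely to fail**

Step 8. Capture of a primary alkyl radical by nickel may be slow, so reduction to the alkane, radical dimerisation and acyl transfer from the activated ester to the arylzinc could erode the coupling. The fallback reverses the polarity of the bond formation and sets out from acid 11. Iododecarboxylation with PhI(OAc)2 and I2 under visible-light irradiation in cyclohexane (a Hunsdiecker-type reaction, run while no electron-rich arene is yet in the molecule) should give methyl (3R,4R)-3,4-bis[(tert-butyldimethylsilyloxy)methyl]-5-iodopentanoate F1. Zinc insertion (Zn dust, LiCl, THF) would convert it into [(2R,3R)-2,3-bis[(tert-butyldimethylsilyloxy)methyl]-5-methoxy-5-oxopentyl]zinc iodide F2. A Pd(OAc)2/SPhos-catalysed Negishi coupling of F2 with aryl bromide 13 in THF then needs no radical capture at nickel and returns to the route at 16.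

Step 12. The primary radical is generated next to the C7 benzyl group and may add to the electron-rich dimethoxyphenyl ring (tetralin closure or 1,4-aryl shift) before nickel intercepts it, on top of the general sluggishness of primary redox-active esters. The fallback sets out from acid 17. Esterification with N-hydroxypyridine-2-thione (DCC, CH2Cl2, in the dark) gives the Barton ester 2-thioxopyridin-1(2H)-yl (3R,4R)-3,4-bis[(tert-butyldimethylsilyloxy)methyl]-5-(3,4-dimethoxyphenyl)pentanoate F3. Its photolysis in the presence of CHI3 (Barton decarboxylative iodination) should trap the radical by iodine-atom transfer faster than it can cyclise and give 4-[(2R,3R)-2,3-bis[(tert-butyldimethylsilyloxy)methyl]-4-iodobutyl]-1,2-dimethoxybenzene F4. Li2CuCl4-catalysed substitution of this primary iodide by Grignard reagent 21 (THF, −20 to 0 °C) is a polar displacement, feasible here because no ester remains, and returns to the route at 23.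

Step 2. Facial discrimination at the aluminium-bound fumarate may be incomplete, or butadiene may polymerise under the Lewis acid, leaving a diastereomer mixture that crystallisation does not fully purify. The fallback keeps the same cycloaddition bonds and ring but takes the absolute configuration from a resolution, and sets out from buta-1,3-diene 4 and commercial diethyl fumarate. An uncatalysed thermal Diels–Alder reaction (toluene, sealed vessel, 150 °C) gives racemic diethyl trans-cyclohex-4-ene-1,2-dicarboxylate F5. Saponification (KOH, aqueous EtOH, then dilute HCl) gives racemic trans-cyclohex-4-ene-1,2-dicarboxylic acid F6. Classical resolution through the crystalline salt with one enantiomer of 1-phenylethylamine (antipode chosen by trial, acid freed with dilute HCl) should deliver (1R,2R)-cyclohex-4-ene-1,2-dicarboxylic acid F7. LiAlH4 reduction of F7 in THF returns to the route at diol 6.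

**Further compounds**
F1 | step 8 | methyl (3R,4R)-3,4-bis[(tert-butyldimethylsilyloxy)methyl]-5-iodopentanoate | IC[C@@H](CO[Si](C)(C)C(C)(C)C)[C@H](CO[Si](C)(C)C(C)(C)C)CC(=O)OC
F2 | step 8 | [(2R,3R)-2,3-bis[(tert-butyldimethylsilyloxy)methyl]-5-methoxy-5-oxopentyl]zinc iodide | I[Zn]C[C@@H](CO[Si](C)(C)C(C)(C)C)[C@H](CO[Si](C)(C)C(C)(C)C)CC(=O)OC
F3 | step 12 | 2-thioxopyridin-1(2H)-yl (3R,4R)-3,4-bis[(tert-butyldimethylsilyloxy)methyl]-5-(3,4-dimethoxyphenyl)pentanoate | COc1ccc(C[C@@H](CO[Si](C)(C)C(C)(C)C)[C@H](CO[Si](C)(C)C(C)(C)C)CC(=O)On2ccccc2=S)cc1OC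
F4 | step 12 | 4-[(2R,3R)-2,3-bis[(tert-butyldimethylsilyloxy)methyl]-4-iodobutyl]-1,2-dimethoxybenzene | COc1ccc(C[C@@H](CO[Si](C)(C)C(C)(C)C)[C@H](CO[Si](C)(C)C(C)(C)C)CI)cc1OC
F5 | step 2 | diethyl trans-cyclohex-4-ene-1,2-dicarboxylate (racemate; one enantiomer written) | C1[C@@H](C(=O)OCC)[C@H](C(=O)OCC)CC=C1
F6 | step 2 | trans-cyclohex-4-ene-1,2-dicarboxylic acid (racemate; one enantiomer written) | C1[C@@H](C(=O)O)[C@H](C(=O)O)CC=C1
F7 | step 2 | (1R,2R)-cyclohex-4-ene-1,2-dicarboxylic acid (single enantiomer) | C1[C@@H](C(=O)O)[C@H](C(=O)O)CC=C1
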